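With the chain numbered from the ketone carbon C1 to the methyl C18, everything rests on cutting C5–C6 and C7–C8. The segment C5–C6=C7–C8–C9(OH), a Z-alkene carrying an alkyl chain on one side and a CH2–carbinol on the other, is read as alkyl metal plus acetylene plus terminal epoxide. In one flask a lithium dialkylcuprate holding C1–C5 (C1 masked as a dimethyl acetal) adds syn to acetylene (C6, C7) and the Z-alkenylcuprate opens (R)-4-methoxybenzyl glycidyl ether at its CH2 (C8–C10), giving C1–C10 with the Z-olefin and the R-carbinol. Two Wittig reactions then add C11–C18; the benzene ring (ring A) is joined to C1 last.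

Key step: step 4

Remark on the chemistry: chain locants follow the C1–C18 numbering of the target. EE = 1-ethoxyethyl; the EE acetal carbons of 25–28 and C1 of carbinol 27 are uncontrolled stereocentres that are erased later, so these compounds are handled as diastereomer mixtures. TES = triethylsilyl, PMB = 4-methoxybenzyl.

Step 1
Reactants: 1 6-bromohex-1-ene
Product: 3 5-bromo-1,1-dimethoxypentane, via 5-bromopentanal 2 (not isolated)
Conditions: O3, CH2Cl2/MeOH, −78 °C; Me2S, −78 °C → rt; then HC(OMe)3, TsOH·H2O (cat.), rt; NaHCO3 quench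
Reagents that add atoms: trimethyl orthoformate, COC(OC)OC (both methoxy groups of 3); ozone, [O-][O+]=O (carbonyl oxygen of intermediate 2 only)
Why: Ozonolysis of the terminal alkene with reductive Me2S work-up gives aldehyde 2, and acid-catalysed acetalisation with the orthoformate in methanol converts it in the same flask into the dimethyl acetal, the primary bromide being inert to both operations.

Step 2
Reactants: 3 5-bromo-1,1-dimethoxypentane
Product: 4 5-iodo-1,1-dimethoxypentane
Conditions: NaI (3 equiv), NaHCO3 (trace), acetone, reflux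
Reagents that add atoms: sodium iodide, [Na+].[I-]
Why: Finkelstein halide exchange (SN2 at the primary carbon) is driven by precipitation of NaBr in acetone and gives the iodide needed for a clean lithium–iodine exchange, the acetal being stable under these neutral conditions.

Step 3
Reactants: 5 (S)-glycidol
Product: 7 (R)-2-{[(4-methoxybenzyl)oxy]methyl}oxirane, via sodium (S)-oxiran-2-ylmethanolate 6 (not isolated)
Conditions: NaH, THF/DMF, 0 °C; then 4-methoxybenzyl chloride, n-Bu4NI (cat.), 0 °C → rt
Reagents that add atoms: 4-methoxybenzyl chloride, COc1ccc(CCl)cc1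
Why: Williamson etherification of the sodium alkoxide touches no bond at the stereocentre (a Payne rearrangement of the glycidol alkoxide is degenerate and returns the same enantiomer), so the configuration is kept and the descriptor changes from S to R only because the CIP priorities change.

Step 4
Reactants: 4 5-iodo-1,1-dimethoxypentane, 8 acetylene, 7 (R)-2-{[(4-methoxybenzyl)oxy]methyl}oxirane
Product: 12 (R,Z)-10,10-dimethoxy-1-[(4-methoxybenzyl)oxy]dec-4-en-2-ol, via 5,5-dimethoxypentyllithium 9 (not isolated), via lithium bis(5,5-dimethoxypentyl)cuprate 10 (not isolated), via lithium bis[(Z)-7,7-dimethoxyhept-1-enyl]cuprate 11 (not isolated)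
Conditions: 4 (2.4 equiv), t-BuLi (2.05 equiv per 4), pentane/Et2O 3:2, −78 °C; CuBr·SMe2 (1.2 equiv), Et2O, −40 °C; HC≡CH (2.4 equiv, metered), −50 → −25 °C; then 7 (1.0 equiv) in THF, −40 → −10 °C; aq. NH4Cl/NH3
Reagents that add atoms: none
Why: The C(sp3)–Cu bonds of 10 insert acetylene by a four-centre syn addition, once per alkyl ligand, so chain and copper end up cis and 11 is Z by construction; this forms C5–C6. An alkenyl ligand of 11 then attacks the less hindered CH2 of epoxide 7 in an SN2 opening with retention of olefin geometry, forming C7–C8. The closest known reaction type is the syn-carbocupration of acetylene by lithium dialkylcuprates followed by alkylation of the (Z)-dialkenylcuprate with an epoxide. No ring is closed and no stereocentre is made: C9 is carried in from 7, whose C–O bond at the CH is not touched. The step needs Z geometry, secured by keeping 11 below −20 °C and by metering two acetylene per copper so that no second insertion occurs, and it needs attack at CH2, secured by sterics and by the ether-assisted approach in Et2O/THF. BF3·OEt2 is left out on purpose because it would ionise the dimethyl acetal towards the cuprate, and the epoxide is the limiting component because only one alkenyl ligand of 11 is transferred.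

Step 5
Reactants: 12 (R,Z)-10,10-dimethoxy-1-[(4-methoxybenzyl)oxy]dec-4-en-2-ol
Product: 13 triethyl{[(2R,4Z)-10,10-dimethoxy-1-[(4-methoxybenzyl)oxy]dec-4-en-2-yl]oxy}silane
Conditions: TESCl, imidazole, CH2Cl2, 0 °C → rt
Reagents that add atoms: chlorotriethylsilane, CC[Si](Cl)(CC)CC
Why: Imidazole-promoted silylation of the secondary alcohol gives a triethylsilyl ether that withstands the oxidations, the Wittig reactions and the aryllithium, yet leaves under the same mild acid as the aryl acetals at the end.

Step 6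
Reactants: 13 triethyl{[(2R,4Z)-10,10-dimethoxy-1-[(4-methoxybenzyl)oxy]dec-4-en-2-yl]oxy}silane
Product: 14 (2R,4Z)-10,10-dimethoxy-2-[(triethylsilyl)oxy]dec-4-en-1-ol
Conditions: DDQ, CH2Cl2/pH 7 phosphate buffer, 0 °C
Reagents that add atoms: none
Why: Oxidative cleavage of the 4-methoxybenzyl ether by DDQ (benzylic hydride abstraction, then hydrolysis of the oxocarbenium ion) is selective for the electron-rich benzyl group, and the buffer keeps the acetal and the silyl ether intact.

Step 7
Reactants: 14 (2R,4Z)-10,10-dimethoxy-2-[(triethylsilyl)oxy]dec-4-en-1-ol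
Product: 15 (2R,4Z)-10,10-dimethoxy-2-[(triethylsilyl)oxy]dec-4-enal
Conditions: Dess–Martin periodinane, pyridine, CH2Cl2, 0 °C → rt; crude 15 used at once
Reagents that add atoms: none
Why: Dess–Martin oxidation of the primary alcohol runs under buffered, non-enolising conditions, so the α-silyloxy aldehyde should form without epimerisation at C9 if it is used crude and at once.

Step 8
Reactants: 15 (2R,4Z)-10,10-dimethoxy-2-[(triethylsilyl)oxy]dec-4-enal
Product: 16 (2E,4R,6Z)-12,12-dimethoxy-4-[(triethylsilyl)oxy]dodeca-2,6-dienal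
Conditions: Ph3P=CHCHO (1.5 equiv), toluene, 70 °C
Reagents that add atoms: (triphenylphosphoranylidene)acetaldehyde, O=CC=P(c1ccccc1)(c1ccccc1)c1ccccc1
Why: Wittig olefination with the stabilised formylmethylene ylide is E-selective (forming C10=C11) and stops after one homologation because the conjugated enal product is much less electrophilic than the α-silyloxy aldehyde.

Step 9
Reactants: 17 (Z)-hex-3-en-1-ol
Product: 18 (Z)-1-iodohex-3-ene
Conditions: I2, PPh3, imidazole, CH2Cl2, 0 °C → rt
Reagents that add atoms: iodine, [I][I]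
Why: Appel-type iodination converts the primary alcohol into the iodide by SN2 displacement of the alkoxyphosphonium ion without touching the Z-alkene.

Step 10
Reactants: 18 (Z)-1-iodohex-3-ene
Product: 19 [(Z)-hex-3-en-1-yl]triphenylphosphonium iodide
Conditions: PPh3, MeCN, reflux
Reagents that add atoms: triphenylphosphine, c1ccc(cc1)P(c1ccccc1)c1ccccc1
Why: SN2 quaternisation of PPh3 by the primary iodide gives the phosphonium salt, the homoallylic Z-alkene being a spectator.

Step 11
Reactants: 19 [(Z)-hex-3-en-1-yl]triphenylphosphonium iodide, 16 (2E,4R,6Z)-12,12-dimethoxy-4-[(triethylsilyl)oxy]dodeca-2,6-dienal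
Product: 21 (6Z,9R,10E,12Z,15Z)-1,1-dimethoxy-9-[(triethylsilyl)oxy]octadeca-6,10,12,15-tetraene, via (Z)-hex-3-enylidenetriphenylphosphorane 20 (not isolated)
Conditions: 19 (1.3 equiv), NaN(SiMe3)2 (1.2 equiv), THF, −78 → 0 °C; then 16, −78 °C → rt
Reagents that add atoms: none
Why: A Z-selective Wittig reaction of the non-stabilised ylide under lithium-free conditions (kinetic cis-oxaphosphetane) forms C12=C13 as the Z-alkene, while the low temperature leaves the E-C10=C11 bond and the C9 stereocentre untouched.

Step 12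
Reactants: 21 (6Z,9R,10E,12Z,15Z)-1,1-dimethoxy-9-[(triethylsilyl)oxy]octadeca-6,10,12,15-tetraene
Product: 23 (6Z,9R,10E,12Z,15Z)-9-[(triethylsilyl)oxy]octadeca-6,10,12,15-tetraenal, via 1-(1-methoxyalkyl)-2,4,6-trimethylpyridinium triflate 22 (not isolated)
Conditions: TESOTf (2 equiv), 2,4,6-collidine (3 equiv), CH2Cl2, 0 °C; then H2O, rt
Reagents that add atoms: water, O
Why: The silyl triflate ionises the dimethyl acetal, collidine traps the oxocarbenium ion as pyridinium salt 22 and water hydrolyses this to the aldehyde, a known acetal cleavage under basic, non-protic conditions that spares the TES ether and never exposes the ionisable dienyl C9–O bond to acid.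

Step 13
Reactants: 24 5-methoxyresorcinol
Product: 25 1,3-bis(1-ethoxyethoxy)-5-methoxybenzene
Conditions: CH3CHClOEt (2.6 equiv), i-Pr2NEt (3 equiv), CH2Cl2, 0 °C → rt
Reagents that add atoms: 1-chloroethyl ethyl ether, CCOC(C)Cl
Why: O-Alkylation of both phenols with the α-chloro ether under amine base gives the acetal-type 1-ethoxyethyl ethers (two uncontrolled acetal stereocentres that are removed in step 16), the basic medium avoiding acid-catalysed C-alkylation of the very electron-rich ring.

Step 14
Reactants: 25 1,3-bis(1-ethoxyethoxy)-5-methoxybenzene, 23 (6Z,9R,10E,12Z,15Z)-9-[(triethylsilyl)oxy]octadeca-6,10,12,15-tetraenal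
Product: 27 (6Z,9R,10E,12Z,15Z)-1-[2,6-bis(1-ethoxyethoxy)-4-methoxyphenyl]-9-[(triethylsilyl)oxy]octadeca-6,10,12,15-tetraen-1-ol, via [2,6-bis(1-ethoxyethoxy)-4-methoxyphenyl]lithium 26 (not isolated)
Conditions: 25 (2.0 equiv), n-BuLi (1.8 equiv), THF, 0 °C, 1 h; then 23 (1.0 equiv), −78 °C; H2O quench; crude 27 taken on without chromatography on acidic silica
Reagents that add atoms: none
Why: Directed ortho-metalation takes place at the ring carbon flanked by both chelating acetal oxygens, and the aryllithium then adds 1,2 to the aldehyde at −78 °C, creating the C1 carbinol centre without control because it is oxidised away in step 15.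

Step 15
Reactants: 27 (6Z,9R,10E,12Z,15Z)-1-[2,6-bis(1-ethoxyethoxy)-4-methoxyphenyl]-9-[(triethylsilyl)oxy]octadeca-6,10,12,15-tetraen-1-ol
Product: 28 (6Z,9R,10E,12Z,15Z)-1-[2,6-bis(1-ethoxyethoxy)-4-methoxyphenyl]-9-[(triethylsilyl)oxy]octadeca-6,10,12,15-tetraen-1-one
Conditions: Dess–Martin periodinane, pyridine, CH2Cl2, 0 °C → rt
Reagents that add atoms: none
Why: Dess–Martin oxidation converts the benzylic carbinol into the aryl ketone under buffered conditions that leave the aryl acetals, the TES ether and the skipped polyene untouched.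

Step 16
Reactants: 28 (6Z,9R,10E,12Z,15Z)-1-[2,6-bis(1-ethoxyethoxy)-4-methoxyphenyl]-9-[(triethylsilyl)oxy]octadeca-6,10,12,15-tetraen-1-one
Product: 29 (6Z,9R,10E,12Z,15Z)-1-(2,6-dihydroxy-4-methoxyphenyl)-9-hydroxyoctadeca-6,10,12,15-tetraen-1-one
Conditions: PPTS (0.3 equiv), MeOH, 0 °C → rt
Reagents that add atoms: none
Why: Mild acid-catalysed methanolysis cleaves both aryl 1-ethoxyethyl acetals by transacetalisation and the secondary TES ether by solvolysis at silicon in one operation, at an acidity too low to ionise the dienyl carbinol, so C9 keeps its R configuration because its C–O bond is never broken.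

Compound list
1 | 6-bromohex-1-ene | C=CCCCCBr | starting material
2 | 5-bromopentanal | O=CCCCCBr | intermediate
3 | 5-bromo-1,1-dimethoxypentane | COC(OC)CCCCBr | intermediate
4 | 5-iodo-1,1-dimethoxypentane | COC(OC)CCCCI | intermediate
5 | (S)-glycidol [(S)-oxiran-2-ylmethanol] | OC[C@H]1CO1 | starting material
6 | sodium (S)-oxiran-2-ylmethanolate | [Na+].[O-]C[C@H]1CO1 | intermediate
7 | (R)-2-{[(4-methoxybenzyl)oxy]methyl}oxirane | COc1ccc(COC[C@H]2CO2)cc1 | intermediate
8 | acetylene | C#C | starting material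
9 | 5,5-dimethoxypentyllithium | [Li]CCCCC(OC)OC | intermediate
10 | lithium bis(5,5-dimethoxypentyl)cuprate | [Li+].COC(OC)CCCC[Cu-]CCCCC(OC)OC | intermediate
11 | lithium bis[(Z)-7,7-dimethoxyhept-1-enyl]cuprate | [Li+].COC(OC)CCCC/C=C\[Cu-]/C=C\CCCCC(OC)OC | intermediate
12 | (R,Z)-10,10-dimethoxy-1-[(4-methoxybenzyl)oxy]dec-4-en-2-ol | COC(OC)CCCC/C=C\C[C@@H](O)COCc1ccc(OC)cc1 | intermediate
13 | triethyl{[(2R,4Z)-10,10-dimethoxy-1-[(4-methoxybenzyl)oxy]dec-4-en-2-yl]oxy}silane | COC(OC)CCCC/C=C\C[C@@H](O[Si](CC)(CC)CC)COCc1ccc(OC)cc1 | intermediate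
14 | (2R,4Z)-10,10-dimethoxy-2-[(triethylsilyl)oxy]dec-4-en-1-ol | COC(OC)CCCC/C=C\C[C@@H](O[Si](CC)(CC)CC)CO | intermediate
15 | (2R,4Z)-10,10-dimethoxy-2-[(triethylsilyl)oxy]dec-4-enal | COC(OC)CCCC/C=C\C[C@@H](O[Si](CC)(CC)CC)C=O | intermediate
16 | (2E,4R,6Z)-12,12-dimethoxy-4-[(triethylsilyl)oxy]dodeca-2,6-dienal | COC(OC)CCCC/C=C\C[C@@H](O[Si](CC)(CC)CC)/C=C/C=O | intermediate
17 | (Z)-hex-3-en-1-ol | CC/C=C\CCO | starting material
18 | (Z)-1-iodohex-3-ene | CC/C=C\CCI | intermediate
19 | [(Z)-hex-3-en-1-yl]triphenylphosphonium iodide | CC/C=C\CC[P+](c1ccccc1)(c1ccccc1)c1ccccc1.[I-] | intermediate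
20 | (Z)-hex-3-enylidenetriphenylphosphorane | CC/C=C\CC=P(c1ccccc1)(c1ccccc1)c1ccccc1 | intermediate
21 | (6Z,9R,10E,12Z,15Z)-1,1-dimethoxy-9-[(triethylsilyl)oxy]octadeca-6,10,12,15-tetraene (numbered from the acetal carbon) | COC(OC)CCCC/C=C\C[C@@H](O[Si](CC)(CC)CC)/C=C/C=C\C/C=C\CC | intermediate
22 | 1-[(6Z,9R,10E,12Z,15Z)-1-methoxy-9-[(triethylsilyl)oxy]octadeca-6,10,12,15-tetraen-1-yl]-2,4,6-trimethylpyridinium triflate (both C1 epimers) | COC(CCCC/C=C\C[C@@H](O[Si](CC)(CC)CC)/C=C/C=C\C/C=C\CC)[n+]1c(C)cc(C)cc1C.[O-]S(=O)(=O)C(F)(F)F | intermediate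
23 | (6Z,9R,10E,12Z,15Z)-9-[(triethylsilyl)oxy]octadeca-6,10,12,15-tetraenal | O=CCCCC/C=C\C[C@@H](O[Si](CC)(CC)CC)/C=C/C=C\C/C=C\CC | intermediate
24 | 5-methoxyresorcinol (5-methoxybenzene-1,3-diol) | COc1cc(O)cc(O)c1 | starting material
25 | 1,3-bis(1-ethoxyethoxy)-5-methoxybenzene (mixture at the acetal carbons) | CCOC(C)Oc1cc(OC)cc(OC(C)OCC)c1 | intermediate
26 | [2,6-bis(1-ethoxyethoxy)-4-methoxyphenyl]lithium | CCOC(C)Oc1cc(OC)cc(OC(C)OCC)c1[Li] | intermediate
27 | (6Z,9R,10E,12Z,15Z)-1-[2,6-bis(1-ethoxyethoxy)-4-methoxyphenyl]-9-[(triethylsilyl)oxy]octadeca-6,10,12,15-tetraen-1-ol (mixture at C1 and the acetal carbons) | CCOC(C)Oc1cc(OC)cc(OC(C)OCC)c1C(O)CCCC/C=C\C[C@@H](O[Si](CC)(CC)CC)/C=C/C=C\C/C=C\CC | intermediate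
28 | (6Z,9R,10E,12Z,15Z)-1-[2,6-bis(1-ethoxyethoxy)-4-methoxyphenyl]-9-[(triethylsilyl)oxy]octadeca-6,10,12,15-tetraen-1-one (mixture at the acetal carbons) | CCOC(C)Oc1cc(OC)cc(OC(C)OCC)c1C(=O)CCCC/C=C\C[C@@H](O[Si](CC)(CC)CC)/C=C/C=C\C/C=C\CC | intermediate
29 | (6Z,9R,10E,12Z,15Z)-1-(2,6-dihydroxy-4-methoxyphenyl)-9-hydroxyoctadeca-6,10,12,15-tetraen-1-one | CC/C=C\C/C=C\C=C\[C@H](O)C/C=C\CCCCC(=O)c1c(O)cc(OC)cc1O | target

Total step count: 16 steps.
Longest linear sequence: 12 steps (steps 1, 2, 4, 5, 6, 7, 8, 11, 12, 14, 15, 16) from 6-bromohex-1-ene.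

Steps most likely to fail

Step 4. The carbometalation may stall or the alkenylcuprate may isomerise or insert a second acetylene on warming, and transfer of the alkenyl ligand to the epoxide may be slow in the absence of a Lewis acid. The fallback sets out from 7 and 4 and comes back at 12. Epoxide 7 is opened at its CH2 with LiC≡CH·H2NCH2CH2NH2 in DMSO at rt to give (R)-1-[(4-methoxybenzyl)oxy]pent-4-yn-2-ol F1. This is doubly deprotonated with n-BuLi (2.1 equiv) in THF/DMPU at −78 → −20 °C to the dilithium alkoxide–acetylide of F1, F2, which is C-alkylated with iodide 4 to give (R)-10,10-dimethoxy-1-[(4-methoxybenzyl)oxy]dec-4-yn-2-ol F3. Semi-hydrogenation of F3 (H2, Pd on CaCO3 poisoned with Pb(OAc)2, quinoline, EtOAc) should then give the Z-alkene 12.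

Step 14. Proton transfer from the enolisable aldehyde to the hindered, basic aryllithium may compete with addition, and the electron-rich benzylic carbinol may ionise during handling before it is oxidised. The fallback sets out from 23 and comes back at 28, so that neither the carbinol 27 nor step 15 is needed. Pinnick oxidation of 23 (NaClO2, NaH2PO4, 2-methylbut-2-ene, t-BuOH/H2O) gives (6Z,9R,10E,12Z,15Z)-9-[(triethylsilyl)oxy]octadeca-6,10,12,15-tetraenoic acid F4. Coupling with MeNHOMe·HCl (EDC·HCl, i-Pr2NEt, CH2Cl2) gives the Weinreb amide (6Z,9R,10E,12Z,15Z)-N-methoxy-N-methyl-9-[(triethylsilyl)oxy]octadeca-6,10,12,15-tetraenamide F5. Acyl substitution of F5 with aryllithium 26 (generated as in step 14, THF, −78 → −20 °C) should deliver ketone 28 directly through the stable chelated tetrahedral intermediate.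

Step 16. While the slower silyl ether cleavage is still running, the freed C9 dienyl carbinol may ionise in the acidic methanol (allylic transposition, methyl ether formation or dehydration towards the conjugated polyene). The fallback sets out from 28 and comes back at 29 and separates the two unmaskings by mechanism. Brief PPTS/MeOH at −10 °C removes only the very labile aryl acetals and gives (6Z,9R,10E,12Z,15Z)-1-(2,6-dihydroxy-4-methoxyphenyl)-9-[(triethylsilyl)oxy]octadeca-6,10,12,15-tetraen-1-one F6, in which C9 is still silylated. n-Bu4NF buffered with AcOH in THF at 0 °C then removes the TES group by attack at silicon, so that the free carbinol never meets acid.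

Further compounds
F1 | step 4 | (R)-1-[(4-methoxybenzyl)oxy]pent-4-yn-2-ol | C#CC[C@@H](O)COCc1ccc(OC)cc1
F2 | step 4 | dilithium alkoxide–acetylide of F1 | [Li]C#CC[C@@H](O[Li])COCc1ccc(OC)cc1
F3 | step 4 | (R)-10,10-dimethoxy-1-[(4-methoxybenzyl)oxy]dec-4-yn-2-ol | COC(OC)CCCCC#CC[C@@H](O)COCc1ccc(OC)cc1
F4 | step 14 | (6Z,9R,10E,12Z,15Z)-9-[(triethylsilyl)oxy]octadeca-6,10,12,15-tetraenoic acid | OC(=O)CCCC/C=C\C[C@@H](O[Si](CC)(CC)CC)/C=C/C=C\C/C=C\CC
F5 | step 14 | (6Z,9R,10E,12Z,15Z)-N-methoxy-N-methyl-9-[(triethylsilyl)oxy]octadeca-6,10,12,15-tetraenamide | CON(C)C(=O)CCCC/C=C\C[C@@H](O[Si](CC)(CC)CC)/C=C/C=C\C/C=C\CC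
F6 | step 16 | (6Z,9R,10E,12Z,15Z)-1-(2,6-dihydroxy-4-methoxyphenyl)-9-[(triethylsilyl)oxy]octadeca-6,10,12,15-tetraen-1-one | CC/C=C\C/C=C\C=C\[C@H](O[Si](CC)(CC)CC)C/C=C\CCCCC(=O)c1c(O)cc(OC)cc1O
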